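**Retrosynthetic overview**

1. The 36-membered lactone (C1–C35 closed through O35) carries its methyl branch at C3, β to the lactone carbonyl C1, so C2–C3 can be an enoate bond of the ring. The methyl is added last by copper-catalysed conjugate addition to a macrocyclic E-enoate, and that enoate comes from Horner–Wadsworth–Emmons closure of an O35 phosphonoacetate onto a C3 aldehyde (the only ring, closed in step 40).
2. The linear C3–C40 chain comes from a 1,5-anti boron aldol (C28–C29) between a C3–C28 methyl ketone (O25 as PMB ether) and a C29–C40 aldehyde, then 1,3-anti reduction at C27. The C3 aldehyde is carried as a terminal vinyl group.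
3. The C3–C28 ketone comes from three copper-catalysed Grignard/epoxide unions (C6–C7, C10–C11, C18–C19) of enantiopure chiral-pool acetonide blocks, because remote 1,5-related centres (C5 to C25) cannot be purified by separation. 2-Methyl-1,3-dithiane supplies C27/C28.
4. The C29–C40 aldehyde comes from Sharpless epoxidation and Me3Al opening of (E)-hept-2-en-1-ol (C35, C36), a dithiane–epoxide union (C33–C34) and an Evans–Tishchenko reduction (C33), which leaves a benzoate on O35 to mark the future lactone oxygen.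

Key step: step 40

Remark on numbering: C1–C40 and O35 are those of the target (C1 lactone carbonyl). In fragment names "as in the target" means the spatial arrangement of the target at that carbon; CIP letters can change with remote groups, and the SMILES in the compound list is decisive. The extra CH2 beyond C3 is lost as formaldehyde in step 39.

Remark on the Grignard reagents: 3 and 17 are each prepared once as a titrated THF stock solution, kept under argon, and drawn on for two epoxide openings (3 for steps 3 and 9, 17 for steps 14 and 18).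

Assumption: the macrocyclic E-enoate is taken to follow the facial preference of acyclic E-enoates under CuI/Tol-BINAP, so (R)-Tol-BINAP is written for methyl delivery to the C3 Re face; the antipodal ligand is used if a model enoate shows the opposite sense. Compounds 1, 4, 9, 28, 33, 38, 39 and 54 are taken as commercial.

**Eight-carbon Grignard block (C11–C18 and C19–C26)**

Step 1
Reactants: 1 2-[(4S)-2,2-dimethyl-1,3-dioxolan-4-yl]ethan-1-ol
Product: 2 (4S)-4-(2-bromoethyl)-2,2-dimethyl-1,3-dioxolane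
Conditions: CBr4, PPh3, Et3N (cat.), CH2Cl2, 0 °C
Reagents that add atoms: carbon tetrabromide, BrC(Br)(Br)Br
Why: Appel bromination of the primary alcohol under near-neutral conditions should leave the acetonide and its stereocentre (later C9, C17 and C25) untouched.

Step 2
Reactants: 2 (4S)-4-(2-bromoethyl)-2,2-dimethyl-1,3-dioxolane
Product: 3 {2-[(4S)-2,2-dimethyl-1,3-dioxolan-4-yl]ethyl}magnesium bromide (titrated THF solution)
Conditions: Mg turnings, 1,2-dibromoethane (cat.), THF, 35 °C; titrated, kept under argon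
Reagents that add atoms: magnesium, [Mg]
Why: Grignard formation by insertion of magnesium into the primary C–Br bond, which should be clean because the acetonide oxygens sit γ and δ to the carbanion and offer no β-elimination path.

Step 3
Reactants: 3 {2-[(4S)-2,2-dimethyl-1,3-dioxolan-4-yl]ethyl}magnesium bromide; 4 (2R)-2-[2-(benzyloxy)ethyl]oxirane
Product: 5 (3S)-1-(benzyloxy)-6-[(4S)-2,2-dimethyl-1,3-dioxolan-4-yl]hexan-3-ol
Conditions: 3 (1.3 equiv), CuI (10 mol%), THF, −30 to 0 °C; aq. NH4Cl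
Reagents that add atoms: none
Why: Copper-catalysed Grignard opening of a terminal epoxide at its CH2 terminus joins two chiral-pool units without touching either stereocentre, giving the 1,5-anti diol pattern used for C13/C17 and C21/C25.

Step 4
Reactants: 5 (3S)-1-(benzyloxy)-6-[(4S)-2,2-dimethyl-1,3-dioxolan-4-yl]hexan-3-ol
Product: 6 TBS ether of 5
Conditions: TBSCl, imidazole, DMF, rt
Reagents that add atoms: tert-butyldimethylsilyl chloride, CC(C)(C)[Si](C)(C)Cl
Why: Standard silylation of an unhindered secondary alcohol; the acetonide is stable to imidazole in DMF.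

Step 5
Reactants: 6 TBS ether of 5
Product: 7 (3S)-3-[(tert-butyldimethylsilyl)oxy]-6-[(4S)-2,2-dimethyl-1,3-dioxolan-4-yl]hexan-1-ol
Conditions: H2 (1 atm), 10% Pd/C, EtOAc, rt
Reagents that add atoms: none
Why: Hydrogenolysis of the benzyl ether under neutral conditions should spare the silyl ether and the acetonide.

Step 6
Reactants: 7 (3S)-3-[(tert-butyldimethylsilyl)oxy]-6-[(4S)-2,2-dimethyl-1,3-dioxolan-4-yl]hexan-1-ol
Product: 8 (4S)-4-{(4S)-6-bromo-4-[(tert-butyldimethylsilyl)oxy]hexyl}-2,2-dimethyl-1,3-dioxolane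
Conditions: CBr4, PPh3, Et3N (cat.), CH2Cl2, 0 °C
Reagents that add atoms: carbon tetrabromide, BrC(Br)(Br)Br
Why: Appel bromination of the primary alcohol gives the bromide from which the γ-silyloxy Grignard reagent is made.

**Western fragment (C3–C28 methyl ketone)**

Step 7
Reactants: 9 (S)-epichlorohydrin
Product: 10 (2S)-1-chloropent-4-en-2-ol
Conditions: vinylMgBr, CuI (5 mol%), THF, −60 to −30 °C
Reagents that add atoms: vinylmagnesium bromide, C=C[Mg]Br
Why: Copper-catalysed vinyl Grignard opening of the epoxide CH2 is faster than chloride displacement at low temperature, so C5 is taken unchanged from the chiral pool.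

Step 8
Reactants: 10 (2S)-1-chloropent-4-en-2-ol
Product: 11 (2S)-2-(prop-2-en-1-yl)oxirane
Conditions: NaOH (powdered), Et2O, rt
Reagents that add atoms: none
Why: Intramolecular Williamson closure of the chlorohydrin forms the epoxide without involving the C5–O bond.

Step 9
Reactants: 11 (2S)-2-(prop-2-en-1-yl)oxirane; 3 {2-[(4S)-2,2-dimethyl-1,3-dioxolan-4-yl]ethyl}magnesium bromide
Product: 12 (4R)-7-[(4S)-2,2-dimethyl-1,3-dioxolan-4-yl]hept-1-en-4-ol (C3–C10; C5 carbinol; C9/C10 acetonide)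
Conditions: 3 (1.3 equiv), CuI (10 mol%), THF, −30 to 0 °C; aq. NH4Cl
Reagents that add atoms: none
Why: Copper-catalysed Grignard opening of the terminal epoxide forms C6–C7 and brings in C9 with fixed configuration.

Step 10
Reactants: 12 (4R)-7-[(4S)-2,2-dimethyl-1,3-dioxolan-4-yl]hept-1-en-4-ol
Product: 13 O5 TBS ether of 12
Conditions: TBSCl, imidazole, DMF, rt
Reagents that add atoms: tert-butyldimethylsilyl chloride, CC(C)(C)[Si](C)(C)Cl
Why: Standard silylation of the secondary homoallylic alcohol.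

Step 11
Reactants: 13 O5 TBS ether of 12
Product: 14 (2S,6R)-6-[(tert-butyldimethylsilyl)oxy]non-8-ene-1,2-diol
Conditions: PPTS (0.2 equiv), MeOH, rt to 35 °C
Reagents that add atoms: none
Why: Acid-catalysed methanolysis (transacetalisation) of a terminal acetonide is expected to be faster than cleavage of a secondary TBS ether under PPTS.

Step 12
Reactants: 14 (2S,6R)-6-[(tert-butyldimethylsilyl)oxy]non-8-ene-1,2-diol
Product: 16 tert-butyldimethyl{[(4R)-7-[(2S)-oxiran-2-yl]hept-1-en-4-yl]oxy}silane (C3–C10 epoxide), via primary tosylate 15 (not isolated)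
Conditions: NaH, N-tosylimidazole, THF, 0 °C to rt
Reagents that add atoms: none
Why: One-pot selective primary sulfonylation and Williamson ring closure converts the 1,2-diol into the terminal epoxide with retention at C9, since only the C10–O bond is exchanged.

Step 13
Reactants: 8 (4S)-4-{(4S)-6-bromo-4-[(tert-butyldimethylsilyl)oxy]hexyl}-2,2-dimethyl-1,3-dioxolane
Product: 17 {(3S)-3-[(tert-butyldimethylsilyl)oxy]-6-[(4S)-2,2-dimethyl-1,3-dioxolan-4-yl]hexyl}magnesium bromide (titrated THF solution)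
Conditions: Mg turnings, 1,2-dibromoethane (cat.), THF, 35 °C; titrated, kept under argon
Reagents that add atoms: magnesium, [Mg]
Why: Grignard formation by insertion of magnesium into the primary C–Br bond, to which the γ-silyloxy group and the remote acetonide are inert, on a scale that covers the couplings of steps 14 and 18.

Step 14
Reactants: 16 C3–C10 epoxide; 17 {(3S)-3-[(tert-butyldimethylsilyl)oxy]-6-[(4S)-2,2-dimethyl-1,3-dioxolan-4-yl]hexyl}magnesium bromide
Product: 18 C3–C18 alcohol (free C9–OH; O5/O13 TBS; C17/C18 acetonide; C3 vinyl)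
Conditions: 17 (1.5 equiv), CuI (10 mol%), THF, −30 to 0 °C; aq. NH4Cl
Reagents that add atoms: none
Why: Copper-catalysed Grignard opening of the terminal epoxide forms C10–C11 and introduces C13 and C17 from the enantiopure block.

Step 15
Reactants: 18 C3–C18 alcohol
Product: 19 C3–C18 tris-TBS ether (O5/O9/O13) with C17/C18 acetonide
Conditions: TBSCl, imidazole, DMAP (cat.), DMF, 35 °C
Reagents that add atoms: tert-butyldimethylsilyl chloride, CC(C)(C)[Si](C)(C)Cl
Why: Standard silylation of the secondary alcohol under conditions that do not disturb the acetonide.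

Step 16
Reactants: 19 C3–C18 tris-TBS ether
Product: 20 C3–C18 17,18-diol (O5/O9/O13 TBS)
Conditions: PPTS (0.2 equiv), MeOH/CH2Cl2, rt to 35 °C
Reagents that add atoms: none
Why: Selective methanolysis of the terminal acetonide in the presence of secondary TBS ethers, as in step 11.

Step 17
Reactants: 20 C3–C18 17,18-diol
Product: 22 C3–C18 epoxide (C17–C18 oxirane; O5/O9/O13 TBS), via primary tosylate 21 (not isolated)
Conditions: NaH, N-tosylimidazole, THF, 0 °C to rt
Reagents that add atoms: none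
Why: One-pot primary sulfonylation and ring closure gives the terminal epoxide with retention at C17.

Step 18
Reactants: 22 C3–C18 epoxide; 17 {(3S)-3-[(tert-butyldimethylsilyl)oxy]-6-[(4S)-2,2-dimethyl-1,3-dioxolan-4-yl]hexyl}magnesium bromide
Product: 23 C3–C26 alcohol (free C17–OH; O5/O9/O13/O21 TBS; C25/C26 acetonide)
Conditions: 17 (1.5 equiv), CuI (10 mol%), THF, −30 to 0 °C; aq. NH4Cl
Reagents that add atoms: none
Why: A second copper-catalysed Grignard opening with the same block forms C18–C19 and introduces C21 and C25.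

Step 19
Reactants: 23 C3–C26 alcohol
Product: 24 C3–C26 pentakis-TBS ether (O5/O9/O13/O17/O21) with C25/C26 acetonide
Conditions: TBSCl, imidazole, DMAP (cat.), DMF, 35 °C
Reagents that add atoms: tert-butyldimethylsilyl chloride, CC(C)(C)[Si](C)(C)Cl
Why: Standard silylation of the secondary alcohol.

Step 20
Reactants: 24 C3–C26 pentakis-TBS ether
Product: 25 C3–C26 25,26-diol
Conditions: PPTS (0.2 equiv), MeOH/CH2Cl2, rt to 35 °C
Reagents that add atoms: none
Why: Selective methanolysis of the terminal acetonide, as in step 11.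

Step 21
Reactants: 25 C3–C26 25,26-diol
Product: 27 C3–C26 epoxide (C25–C26 oxirane), via primary tosylate 26 (not isolated)
Conditions: NaH, N-tosylimidazole, THF, 0 °C to rt
Reagents that add atoms: none
Why: One-pot primary sulfonylation and ring closure gives the terminal epoxide with retention at C25.

Step 22
Reactants: 27 C3–C26 epoxide; 28 2-methyl-1,3-dithiane
Product: 30 C3–C28 alcohol (free C25–OH; C27 as 2-methyl-1,3-dithiane), via 2-lithio-2-methyl-1,3-dithiane 29 (not isolated)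
Conditions: 28, n-BuLi, THF, −20 °C; then 27, −20 to 0 °C
Reagents that add atoms: none
Why: Corey–Seebach acyl-anion opening of the terminal epoxide forms C26–C27 and installs the methyl ketone in masked form.

Step 23
Reactants: 30 C3–C28 alcohol
Product: 31 O25 PMB ether of 30
Conditions: NaH, PMBCl, Bu4NI (cat.), THF/DMF, 0 °C to rt
Reagents that add atoms: 4-methoxybenzyl chloride, COc1ccc(CCl)cc1
Why: Williamson etherification installs the benzylic ether needed for 1,5-anti induction in the aldol; the nearest silyl ether is 1,5-related, so silyl migration is not expected.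

Step 24
Reactants: 31 O25 PMB ether of 30
Product: 32 C3–C28 methyl ketone (C27 ketone; O25 PMB; O5/O9/O13/O17/O21 TBS; C3 vinyl)
Conditions: MeI, CaCO3, MeCN/THF/H2O, 45 °C
Reagents that add atoms: water, O
Why: Alkylative hydrolysis of the dithiane under neutral conditions should unmask the ketone without affecting the alkene, the PMB ether or the silyl ethers.

**Eastern fragment (C29–C40 aldehyde)**

Step 25
Reactants: 33 (E)-hept-2-en-1-ol
Product: 34 [(2R,3R)-3-butyloxiran-2-yl]methanol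
Conditions: Ti(OiPr)4 (cat.), D-(−)-diisopropyl tartrate (cat.), t-BuOOH, 4 Å MS, CH2Cl2, −20 °C
Reagents that add atoms: tert-butyl hydroperoxide, CC(C)(C)OO
Why: Sharpless asymmetric epoxidation of an E-allylic alcohol with the D-tartrate ligand delivers oxygen to the face that gives the (2R,3R)-epoxy alcohol.

Step 26
Reactants: 34 [(2R,3R)-3-butyloxiran-2-yl]methanol
Product: 35 (2S,3S)-3-methylheptane-1,2-diol
Conditions: Me3Al (3 equiv), hexane/CH2Cl2, 0 °C to rt
Reagents that add atoms: trimethylaluminium, C[Al](C)C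
Why: Trimethylaluminium opens 2,3-epoxy alcohols regioselectively at C3 with inversion through the aluminium alkoxide, which sets the C36 methyl centre while the C35 carbinol is retained.

Step 27
Reactants: 35 (2S,3S)-3-methylheptane-1,2-diol
Product: 37 (2S)-2-[(2S)-hexan-2-yl]oxirane (C34–C40 epoxide), via primary tosylate 36 (not isolated)
Conditions: NaH, N-tosylimidazole, THF, 0 °C to rt
Reagents that add atoms: none
Why: One-pot primary sulfonylation and Williamson closure gives the terminal epoxide with retention at C35.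

Step 28
Reactants: 38 1,3-dithiane; 39 5-bromopent-1-ene
Product: 41 2-(pent-4-en-1-yl)-1,3-dithiane, via 2-lithio-1,3-dithiane 40 (not isolated)
Conditions: n-BuLi, THF, −30 °C; then 39, −30 °C to rt
Reagents that add atoms: none
Why: Corey–Seebach alkylation of lithiated dithiane with a primary bromide gives the C29–C33 unit, with C33 as the masked carbonyl and the alkene as the masked C29 aldehyde.

Step 29
Reactants: 41 2-(pent-4-en-1-yl)-1,3-dithiane; 37 (2S)-2-[(2S)-hexan-2-yl]oxirane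
Product: 43 (2R,3S)-3-methyl-1-[2-(pent-4-en-1-yl)-1,3-dithian-2-yl]heptan-2-ol, via lithiated dithiane 42 (not isolated)
Conditions: t-BuLi, THF/HMPA, −78 °C; then 37, −78 to −30 °C
Reagents that add atoms: none
Why: The 2-alkyl dithiane anion opens the terminal epoxide at its CH2 carbon (C33–C34 bond), leaving the C35 carbinol free and configurationally intact.

Step 30
Reactants: 43 (2R,3S)-3-methyl-1-[2-(pent-4-en-1-yl)-1,3-dithian-2-yl]heptan-2-ol
Product: 44 (8R,9S)-8-hydroxy-9-methyltridec-1-en-6-one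
Conditions: MeI, CaCO3, MeCN/H2O, 40 °C
Reagents that add atoms: water, O
Why: Neutral alkylative dithiane hydrolysis should give the β-hydroxy ketone without elimination or retro-aldol cleavage.

Step 31
Reactants: 44 (8R,9S)-8-hydroxy-9-methyltridec-1-en-6-one
Product: 45 (6S,8R,9S)-6-hydroxy-9-methyltridec-1-en-8-yl benzoate
Conditions: PhCHO (5 equiv), SmI2 (0.3 equiv), THF, −10 °C
Reagents that add atoms: benzaldehyde, O=Cc1ccccc1
Why: Evans–Tishchenko reduction transfers hydride intramolecularly from the samarium-bound hemiacetal through a chair transition state, so C33 is set 1,3-anti to C35 while O35 emerges as the benzoate.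

Step 32
Reactants: 45 (6S,8R,9S)-6-hydroxy-9-methyltridec-1-en-8-yl benzoate
Product: 46 (6S,8R,9S)-6-[(tert-butyldimethylsilyl)oxy]-9-methyltridec-1-en-8-yl benzoate
Conditions: TBSOTf, 2,6-lutidine, CH2Cl2, −78 °C
Reagents that add atoms: tert-butyldimethylsilyl trifluoromethanesulfonate, CC(C)(C)[Si](C)(C)OS(=O)(=O)C(F)(F)F
Why: Silylation with the triflate and a hindered base at low temperature should protect O33 before any 1,3-benzoate migration can occur.

Step 33
Reactants: 46 (6S,8R,9S)-6-[(tert-butyldimethylsilyl)oxy]-9-methyltridec-1-en-8-yl benzoate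
Product: 48 (5S,7R,8S)-5-[(tert-butyldimethylsilyl)oxy]-8-methyl-1-oxododecan-7-yl benzoate (C29–C40 aldehyde), via ozonide 47 (not isolated)
Conditions: O3, CH2Cl2, −78 °C; then PPh3, −78 °C to rt
Reagents that add atoms: ozone, [O-][O+]=O
Why: Ozonolysis with reductive work-up cleaves the only alkene to the C29 aldehyde; ester and silyl ether are inert.

**Union and end game**

Step 34
Reactants: 32 C3–C28 methyl ketone; 48 C29–C40 aldehyde
Product: 50 C3–C40 aldol adduct (C29–OH; C27 ketone; O25 PMB; O35 benzoate; six TBS ethers), via dibutylboron enolate 49 (not isolated)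
Conditions: Bu2BOTf, i-Pr2NEt, Et2O, −78 °C; then 48 (1.3 equiv), −78 to −20 °C; pH 7 buffer, MeOH, H2O2, 0 °C
Reagents that add atoms: none
Why: Boron-mediated methyl ketone aldol in which the β-PMB ether of the enolate directs 1,5-anti addition, so C29 is set relative to C25 while the C28–C29 bond joins the two halves.

Step 35
Reactants: 50 C3–C40 aldol adduct
Product: 51 C3–C40 27,29-diol (27,29-anti; 25,27-syn)
Conditions: Me4NBH(OAc)3, MeCN/AcOH/THF, −30 to −20 °C
Reagents that add atoms: none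
Why: Evans–Saksena reduction delivers hydride intramolecularly from the C29 alkoxy-bound acetoxyborohydride, setting C27 1,3-anti to C29.

Step 36
Reactants: 51 C3–C40 27,29-diol
Product: 52 fully protected C3–C40 chain (eight TBS ethers; O25 PMB; O35 benzoate; C3 vinyl)
Conditions: TBSOTf, 2,6-lutidine, CH2Cl2, −78 to 0 °C
Reagents that add atoms: tert-butyldimethylsilyl trifluoromethanesulfonate, CC(C)(C)[Si](C)(C)OS(=O)(=O)C(F)(F)F
Why: Exhaustive silylation of the two secondary alcohols with the reactive triflate.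

Step 37
Reactants: 52 fully protected C3–C40 chain
Product: 53 C3–C40 O35 alcohol (eight TBS ethers; O25 PMB; C3 vinyl)
Conditions: i-Bu2AlH, CH2Cl2, −78 °C
Reagents that add atoms: none
Why: Reductive cleavage of the benzoate frees only O35, since silyl ethers, the PMB ether and the alkene do not react with the hydride.

Step 38
Reactants: 53 C3–C40 O35 alcohol; 54 diethylphosphonoacetic acid
Product: 55 C3–C40 O35 diethylphosphonoacetate (C3 vinyl)
Conditions: DCC, DMAP (cat.), CH2Cl2, 0 °C to rt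
Reagents that add atoms: none
Why: Steglich esterification acylates the single free, hindered secondary alcohol intermolecularly.

Step 39
Reactants: 55 C3–C40 O35 diethylphosphonoacetate
Product: 57 C3 aldehyde with O35 diethylphosphonoacetate (eight TBS ethers; O25 PMB), via vicinal diol 56 (not isolated)
Conditions: OsO4 (2 mol%), NaIO4, 2,6-lutidine, dioxane/THF/H2O, rt
Reagents that add atoms: osmium tetroxide, O=[Os](=O)(=O)=O; sodium periodate, [Na+].[O-]I(=O)(=O)=O
Why: Lemieux–Johnson dihydroxylation and periodate cleavage of the only alkene unmasks the C3 aldehyde without exposing the PMB ether to ozone.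

Step 40
Reactants: 57 C3 aldehyde with O35 diethylphosphonoacetate
Product: 58 36-membered (2E)-enoate lactone without the C3 methyl group (eight TBS ethers; O25 PMB)
Conditions: LiCl, DBU, MeCN/THF, rt, slow addition of 57 to 0.5 mM final concentration
Reagents that add atoms: none
Why: Lithium chelation of the phosphonoacetate lowers its pKa so that DBU deprotonates it; the lithium phosphonate enolate adds to the C3 aldehyde and the oxaphosphetane collapses with loss of lithium diethyl phosphate to give the C2=C3 double bond. The closest known reaction type is the intramolecular Horner–Wadsworth–Emmons olefination under Masamune–Roush conditions used to close large macrolide enoates. The 36-membered ring closes end to end by C=C formation next to the preformed O35 ester, a strain-free closure whose only handicap is entropic and which is therefore run by slow addition at high dilution. No stereocentre is formed; the E geometry follows from the reversible addition and syn elimination of a stabilised phosphonate. The step needs ring closure to outrun oligomerisation and the aldehyde to survive the base; dilution secures the first, and the mild amine/LiCl base together with a poor silyloxy leaving group at C5 and the absence of a stereocentre at C4 secure the second.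

Step 41
Reactants: 58 36-membered (2E)-enoate lactone
Product: 59 C3-methyl macrolactone (eight TBS ethers; O25 PMB)
Conditions: MeMgBr, CuI (10 mol%), (R)-Tol-BINAP (15 mol%), t-BuOMe, −20 °C
Reagents that add atoms: methylmagnesium bromide, C[Mg]Br
Why: Copper-catalysed asymmetric conjugate addition of a Grignard reagent to an E-α,β-unsaturated ester, in which the Tol-BINAP-bound methylcopper species is expected to add to the C3 Re face and set the (3R) centre by catalyst control.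

Step 42
Reactants: 59 C3-methyl macrolactone
Product: 60 C25 alcohol of the macrolactone (eight TBS ethers)
Conditions: DDQ, CH2Cl2/pH 7 buffer, 0 °C to rt
Reagents that add atoms: none
Why: Oxidative cleavage of the PMB ether by DDQ through the benzylic oxocarbenium ion, to which the saturated lactone and silyl ethers are inert.

Step 43
Reactants: 60 C25 alcohol of the macrolactone
Product: 61 target macrolactone nonaol CNP0225459.2
Conditions: HF·pyridine, pyridine, THF, 0 °C to rt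
Reagents that add atoms: none
Why: Global fluoride-mediated desilylation under buffered conditions should remove all eight TBS ethers while keeping acyl migration of the lactone to the neighbouring O33 hydroxyl to a minimum.

**Compound list**

1 | 2-[(4S)-2,2-dimethyl-1,3-dioxolan-4-yl]ethan-1-ol | OCC[C@H]1COC(C)(C)O1 | starting material
2 | (4S)-4-(2-bromoethyl)-2,2-dimethyl-1,3-dioxolane | BrCC[C@H]1COC(C)(C)O1 | intermediate
3 | {2-[(4S)-2,2-dimethyl-1,3-dioxolan-4-yl]ethyl}magnesium bromide | Br[Mg]CC[C@H]1COC(C)(C)O1 | intermediate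
4 | (2R)-2-[2-(benzyloxy)ethyl]oxirane | c1ccccc1COCC[C@@H]1CO1 | starting material
5 | (3S)-1-(benzyloxy)-6-[(4S)-2,2-dimethyl-1,3-dioxolan-4-yl]hexan-3-ol | c1ccccc1COCC[C@@H](O)CCC[C@H]1COC(C)(C)O1 | intermediate
6 | {[(3S)-1-(benzyloxy)-6-[(4S)-2,2-dimethyl-1,3-dioxolan-4-yl]hexan-3-yl]oxy}(tert-butyl)dimethylsilane | c1ccccc1COCC[C@@H](O[Si](C)(C)C(C)(C)C)CCC[C@H]1COC(C)(C)O1 | intermediate
7 | (3S)-3-[(tert-butyldimethylsilyl)oxy]-6-[(4S)-2,2-dimethyl-1,3-dioxolan-4-yl]hexan-1-ol | OCC[C@@H](O[Si](C)(C)C(C)(C)C)CCC[C@H]1COC(C)(C)O1 | intermediate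
8 | (4S)-4-{(4S)-6-bromo-4-[(tert-butyldimethylsilyl)oxy]hexyl}-2,2-dimethyl-1,3-dioxolane | BrCC[C@@H](O[Si](C)(C)C(C)(C)C)CCC[C@H]1COC(C)(C)O1 | intermediate
9 | (S)-epichlorohydrin, (2S)-2-(chloromethyl)oxirane | ClC[C@@H]1CO1 | starting material
10 | (2S)-1-chloropent-4-en-2-ol | C=CC[C@H](O)CCl | intermediate
11 | (2S)-2-(prop-2-en-1-yl)oxirane | C=CC[C@H]1CO1 | intermediate
12 | (4R)-7-[(4S)-2,2-dimethyl-1,3-dioxolan-4-yl]hept-1-en-4-ol (C3–C10) | C=CC[C@H](O)CCC[C@H]1COC(C)(C)O1 | intermediate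
13 | tert-butyl{[(4R)-7-[(4S)-2,2-dimethyl-1,3-dioxolan-4-yl]hept-1-en-4-yl]oxy}dimethylsilane | C=CC[C@H](O[Si](C)(C)C(C)(C)C)CCC[C@H]1COC(C)(C)O1 | intermediate
14 | (2S,6R)-6-[(tert-butyldimethylsilyl)oxy]non-8-ene-1,2-diol | C=CC[C@H](O[Si](C)(C)C(C)(C)C)CCC[C@H](O)CO | intermediate
15 | (2S,6R)-6-[(tert-butyldimethylsilyl)oxy]-2-hydroxynon-8-en-1-yl 4-methylbenzenesulfonate | C=CC[C@H](O[Si](C)(C)C(C)(C)C)CCC[C@H](O)COS(=O)(=O)c1ccc(C)cc1 | intermediate
16 | tert-butyldimethyl{[(4R)-7-[(2S)-oxiran-2-yl]hept-1-en-4-yl]oxy}silane (C3–C10 epoxide) | C=CC[C@H](O[Si](C)(C)C(C)(C)C)CCC[C@H]1CO1 | intermediate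
17 | {(3S)-3-[(tert-butyldimethylsilyl)oxy]-6-[(4S)-2,2-dimethyl-1,3-dioxolan-4-yl]hexyl}magnesium bromide | Br[Mg]CC[C@@H](O[Si](C)(C)C(C)(C)C)CCC[C@H]1COC(C)(C)O1 | intermediate
18 | C3–C18 alcohol: CH2=CH–CH2–CH(OTBS)–(CH2)3–CH(OH)–(CH2)3–CH(OTBS)–(CH2)3–[C17/C18 diol acetonide]; C5, C9, C13, C17 as in the target | C=CC[C@H](O[Si](C)(C)C(C)(C)C)CCC[C@H](O)CCC[C@@H](O[Si](C)(C)C(C)(C)C)CCC[C@H]1COC(C)(C)O1 | intermediate
19 | C3–C18 tris-TBS ether (O5, O9, O13) with C17/C18 acetonide | C=CC[C@H](O[Si](C)(C)C(C)(C)C)CCC[C@H](O[Si](C)(C)C(C)(C)C)CCC[C@@H](O[Si](C)(C)C(C)(C)C)CCC[C@H]1COC(C)(C)O1 | intermediate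
20 | C3–C18 17,18-diol (O5, O9, O13 TBS) | C=CC[C@H](O[Si](C)(C)C(C)(C)C)CCC[C@H](O[Si](C)(C)C(C)(C)C)CCC[C@@H](O[Si](C)(C)C(C)(C)C)CCC[C@H](O)CO | intermediate
21 | C18 tosylate of 20 | C=CC[C@H](O[Si](C)(C)C(C)(C)C)CCC[C@H](O[Si](C)(C)C(C)(C)C)CCC[C@@H](O[Si](C)(C)C(C)(C)C)CCC[C@H](O)COS(=O)(=O)c1ccc(C)cc1 | intermediate
22 | C3–C18 epoxide (C17–C18 oxirane; O5, O9, O13 TBS) | C=CC[C@H](O[Si](C)(C)C(C)(C)C)CCC[C@H](O[Si](C)(C)C(C)(C)C)CCC[C@@H](O[Si](C)(C)C(C)(C)C)CCC[C@H]1CO1 | intermediate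
23 | C3–C26 alcohol (free C17–OH; O5, O9, O13, O21 TBS; C25/C26 acetonide); C5–C25 centres as in the target | C=CC[C@H](O[Si](C)(C)C(C)(C)C)CCC[C@H](O[Si](C)(C)C(C)(C)C)CCC[C@@H](O[Si](C)(C)C(C)(C)C)CCC[C@H](O)CCC[C@@H](O[Si](C)(C)C(C)(C)C)CCC[C@H]1COC(C)(C)O1 | intermediate
24 | C3–C26 pentakis-TBS ether (O5, O9, O13, O17, O21) with C25/C26 acetonide | C=CC[C@H](O[Si](C)(C)C(C)(C)C)CCC[C@H](O[Si](C)(C)C(C)(C)C)CCC[C@@H](O[Si](C)(C)C(C)(C)C)CCC[C@H](O[Si](C)(C)C(C)(C)C)CCC[C@@H](O[Si](C)(C)C(C)(C)C)CCC[C@H]1COC(C)(C)O1 | intermediate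
25 | C3–C26 25,26-diol (five TBS ethers) | C=CC[C@H](O[Si](C)(C)C(C)(C)C)CCC[C@H](O[Si](C)(C)C(C)(C)C)CCC[C@@H](O[Si](C)(C)C(C)(C)C)CCC[C@H](O[Si](C)(C)C(C)(C)C)CCC[C@@H](O[Si](C)(C)C(C)(C)C)CCC[C@H](O)CO | intermediate
26 | C26 tosylate of 25 | C=CC[C@H](O[Si](C)(C)C(C)(C)C)CCC[C@H](O[Si](C)(C)C(C)(C)C)CCC[C@@H](O[Si](C)(C)C(C)(C)C)CCC[C@H](O[Si](C)(C)C(C)(C)C)CCC[C@@H](O[Si](C)(C)C(C)(C)C)CCC[C@H](O)COS(=O)(=O)c1ccc(C)cc1 | intermediate
27 | C3–C26 epoxide (C25–C26 oxirane; five TBS ethers) | C=CC[C@H](O[Si](C)(C)C(C)(C)C)CCC[C@H](O[Si](C)(C)C(C)(C)C)CCC[C@@H](O[Si](C)(C)C(C)(C)C)CCC[C@H](O[Si](C)(C)C(C)(C)C)CCC[C@@H](O[Si](C)(C)C(C)(C)C)CCC[C@H]1CO1 | intermediate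
28 | 2-methyl-1,3-dithiane | CC1SCCCS1 | starting material
29 | 2-lithio-2-methyl-1,3-dithiane | [Li]C1(C)SCCCS1 | intermediate
30 | C3–C28 alcohol (free C25–OH; C27 as 2-methyl-1,3-dithiane; five TBS ethers) | C=CC[C@H](O[Si](C)(C)C(C)(C)C)CCC[C@H](O[Si](C)(C)C(C)(C)C)CCC[C@@H](O[Si](C)(C)C(C)(C)C)CCC[C@H](O[Si](C)(C)C(C)(C)C)CCC[C@@H](O[Si](C)(C)C(C)(C)C)CCC[C@H](O)CC1(C)SCCCS1 | intermediate
31 | O25 PMB ether of 30 | C=CC[C@H](O[Si](C)(C)C(C)(C)C)CCC[C@H](O[Si](C)(C)C(C)(C)C)CCC[C@@H](O[Si](C)(C)C(C)(C)C)CCC[C@H](O[Si](C)(C)C(C)(C)C)CCC[C@@H](O[Si](C)(C)C(C)(C)C)CCC[C@H](OCc1ccc(OC)cc1)CC1(C)SCCCS1 | intermediate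
32 | C3–C28 methyl ketone (C27 ketone; O25 PMB; O5, O9, O13, O17, O21 TBS; C3 vinyl) | C=CC[C@H](O[Si](C)(C)C(C)(C)C)CCC[C@H](O[Si](C)(C)C(C)(C)C)CCC[C@@H](O[Si](C)(C)C(C)(C)C)CCC[C@H](O[Si](C)(C)C(C)(C)C)CCC[C@@H](O[Si](C)(C)C(C)(C)C)CCC[C@H](OCc1ccc(OC)cc1)CC(C)=O | intermediate
33 | (E)-hept-2-en-1-ol | CCCC/C=C/CO | starting material
34 | [(2R,3R)-3-butyloxiran-2-yl]methanol | CCCC[C@H]1O[C@@H]1CO | intermediate
35 | (2S,3S)-3-methylheptane-1,2-diol | CCCC[C@H](C)[C@H](O)CO | intermediate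
36 | (2S,3S)-2-hydroxy-3-methylheptyl 4-methylbenzenesulfonate | CCCC[C@H](C)[C@H](O)COS(=O)(=O)c1ccc(C)cc1 | intermediate
37 | (2S)-2-[(2S)-hexan-2-yl]oxirane (C34–C40) | CCCC[C@H](C)[C@H]1CO1 | intermediate
38 | 1,3-dithiane | C1CSCSC1 | starting material
39 | 5-bromopent-1-ene | C=CCCCBr | starting material
40 | 2-lithio-1,3-dithiane | [Li]C1SCCCS1 | intermediate
41 | 2-(pent-4-en-1-yl)-1,3-dithiane | C=CCCCC1SCCCS1 | intermediate
42 | 2-lithio-2-(pent-4-en-1-yl)-1,3-dithiane | [Li]C1(CCCC=C)SCCCS1 | intermediate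
43 | (2R,3S)-3-methyl-1-[2-(pent-4-en-1-yl)-1,3-dithian-2-yl]heptan-2-ol | CCCC[C@H](C)[C@H](O)CC1(CCCC=C)SCCCS1 | intermediate
44 | (8R,9S)-8-hydroxy-9-methyltridec-1-en-6-one | CCCC[C@H](C)[C@H](O)CC(=O)CCCC=C | intermediate
45 | (6S,8R,9S)-6-hydroxy-9-methyltridec-1-en-8-yl benzoate | CCCC[C@H](C)[C@H](OC(=O)c1ccccc1)C[C@@H](O)CCCC=C | intermediate
46 | (6S,8R,9S)-6-[(tert-butyldimethylsilyl)oxy]-9-methyltridec-1-en-8-yl benzoate | CCCC[C@H](C)[C@H](OC(=O)c1ccccc1)C[C@@H](O[Si](C)(C)C(C)(C)C)CCCC=C | intermediate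
47 | ozonide (1,2,4-trioxolane) of 46, mixture at the ring carbon | CCCC[C@H](C)[C@H](OC(=O)c1ccccc1)C[C@@H](O[Si](C)(C)C(C)(C)C)CCCC1OCOO1 | intermediate
48 | (5S,7R,8S)-5-[(tert-butyldimethylsilyl)oxy]-8-methyl-1-oxododecan-7-yl benzoate (C29–C40 aldehyde) | CCCC[C@H](C)[C@H](OC(=O)c1ccccc1)C[C@@H](O[Si](C)(C)C(C)(C)C)CCCC=O | intermediate
49 | dibutylboron enolate of 32 (C27–C28 enol borinate) | C=C(OB(CCCC)CCCC)C[C@@H](OCc1ccc(OC)cc1)CCC[C@H](O[Si](C)(C)C(C)(C)C)CCC[C@@H](O[Si](C)(C)C(C)(C)C)CCC[C@H](O[Si](C)(C)C(C)(C)C)CCC[C@@H](O[Si](C)(C)C(C)(C)C)CCC[C@@H](O[Si](C)(C)C(C)(C)C)CC=C | intermediate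
50 | C3–C40 aldol adduct (C29–OH; C27 ketone; O25 PMB; O35 benzoate; O5, O9, O13, O17, O21, O33 TBS) | CCCC[C@H](C)[C@H](OC(=O)c1ccccc1)C[C@@H](O[Si](C)(C)C(C)(C)C)CCC[C@H](O)CC(=O)C[C@@H](OCc1ccc(OC)cc1)CCC[C@H](O[Si](C)(C)C(C)(C)C)CCC[C@@H](O[Si](C)(C)C(C)(C)C)CCC[C@H](O[Si](C)(C)C(C)(C)C)CCC[C@@H](O[Si](C)(C)C(C)(C)C)CCC[C@@H](O[Si](C)(C)C(C)(C)C)CC=C | intermediate
51 | C3–C40 27,29-diol (all centres as in the target) | CCCC[C@H](C)[C@H](OC(=O)c1ccccc1)C[C@@H](O[Si](C)(C)C(C)(C)C)CCC[C@H](O)C[C@@H](O)C[C@@H](OCc1ccc(OC)cc1)CCC[C@H](O[Si](C)(C)C(C)(C)C)CCC[C@@H](O[Si](C)(C)C(C)(C)C)CCC[C@H](O[Si](C)(C)C(C)(C)C)CCC[C@@H](O[Si](C)(C)C(C)(C)C)CCC[C@@H](O[Si](C)(C)C(C)(C)C)CC=C | intermediate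
52 | fully protected C3–C40 chain (eight TBS ethers; O25 PMB; O35 benzoate; C3 vinyl) | CCCC[C@H](C)[C@H](OC(=O)c1ccccc1)C[C@@H](O[Si](C)(C)C(C)(C)C)CCC[C@H](O[Si](C)(C)C(C)(C)C)C[C@@H](O[Si](C)(C)C(C)(C)C)C[C@@H](OCc1ccc(OC)cc1)CCC[C@H](O[Si](C)(C)C(C)(C)C)CCC[C@@H](O[Si](C)(C)C(C)(C)C)CCC[C@H](O[Si](C)(C)C(C)(C)C)CCC[C@@H](O[Si](C)(C)C(C)(C)C)CCC[C@@H](O[Si](C)(C)C(C)(C)C)CC=C | intermediate
53 | C3–C40 O35 alcohol (eight TBS ethers; O25 PMB; C3 vinyl) | CCCC[C@H](C)[C@H](O)C[C@@H](O[Si](C)(C)C(C)(C)C)CCC[C@H](O[Si](C)(C)C(C)(C)C)C[C@@H](O[Si](C)(C)C(C)(C)C)C[C@@H](OCc1ccc(OC)cc1)CCC[C@H](O[Si](C)(C)C(C)(C)C)CCC[C@@H](O[Si](C)(C)C(C)(C)C)CCC[C@H](O[Si](C)(C)C(C)(C)C)CCC[C@@H](O[Si](C)(C)C(C)(C)C)CCC[C@@H](O[Si](C)(C)C(C)(C)C)CC=C | intermediate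
54 | diethylphosphonoacetic acid | OC(=O)CP(=O)(OCC)OCC | starting material
55 | C3–C40 O35 diethylphosphonoacetate (C3 vinyl) | CCCC[C@H](C)[C@H](OC(=O)CP(=O)(OCC)OCC)C[C@@H](O[Si](C)(C)C(C)(C)C)CCC[C@H](O[Si](C)(C)C(C)(C)C)C[C@@H](O[Si](C)(C)C(C)(C)C)C[C@@H](OCc1ccc(OC)cc1)CCC[C@H](O[Si](C)(C)C(C)(C)C)CCC[C@@H](O[Si](C)(C)C(C)(C)C)CCC[C@H](O[Si](C)(C)C(C)(C)C)CCC[C@@H](O[Si](C)(C)C(C)(C)C)CCC[C@@H](O[Si](C)(C)C(C)(C)C)CC=C | intermediate
56 | vicinal diol from dihydroxylation of the vinyl group of 55, mixture at C3 | CCCC[C@H](C)[C@H](OC(=O)CP(=O)(OCC)OCC)C[C@@H](O[Si](C)(C)C(C)(C)C)CCC[C@H](O[Si](C)(C)C(C)(C)C)C[C@@H](O[Si](C)(C)C(C)(C)C)C[C@@H](OCc1ccc(OC)cc1)CCC[C@H](O[Si](C)(C)C(C)(C)C)CCC[C@@H](O[Si](C)(C)C(C)(C)C)CCC[C@H](O[Si](C)(C)C(C)(C)C)CCC[C@@H](O[Si](C)(C)C(C)(C)C)CCC[C@@H](O[Si](C)(C)C(C)(C)C)CC(O)CO | intermediate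
57 | C3 aldehyde with O35 diethylphosphonoacetate (olefination precursor; eight TBS ethers; O25 PMB) | CCCC[C@H](C)[C@H](OC(=O)CP(=O)(OCC)OCC)C[C@@H](O[Si](C)(C)C(C)(C)C)CCC[C@H](O[Si](C)(C)C(C)(C)C)C[C@@H](O[Si](C)(C)C(C)(C)C)C[C@@H](OCc1ccc(OC)cc1)CCC[C@H](O[Si](C)(C)C(C)(C)C)CCC[C@@H](O[Si](C)(C)C(C)(C)C)CCC[C@H](O[Si](C)(C)C(C)(C)C)CCC[C@@H](O[Si](C)(C)C(C)(C)C)CCC[C@@H](O[Si](C)(C)C(C)(C)C)CC=O | intermediate
58 | 36-membered (2E)-enoate lactone without the C3 methyl group (eight TBS ethers; O25 PMB) | CCCC[C@H](C)[C@H]1C[C@@H](O[Si](C)(C)C(C)(C)C)CCC[C@H](O[Si](C)(C)C(C)(C)C)C[C@@H](O[Si](C)(C)C(C)(C)C)C[C@@H](OCc2ccc(OC)cc2)CCC[C@H](O[Si](C)(C)C(C)(C)C)CCC[C@@H](O[Si](C)(C)C(C)(C)C)CCC[C@H](O[Si](C)(C)C(C)(C)C)CCC[C@@H](O[Si](C)(C)C(C)(C)C)CCC[C@@H](O[Si](C)(C)C(C)(C)C)C/C=C/C(=O)O1 | intermediate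
59 | (3R)-3-methyl macrolactone (eight TBS ethers; O25 PMB) | CCCC[C@H](C)[C@H]1C[C@@H](O[Si](C)(C)C(C)(C)C)CCC[C@H](O[Si](C)(C)C(C)(C)C)C[C@@H](O[Si](C)(C)C(C)(C)C)C[C@@H](OCc2ccc(OC)cc2)CCC[C@H](O[Si](C)(C)C(C)(C)C)CCC[C@@H](O[Si](C)(C)C(C)(C)C)CCC[C@H](O[Si](C)(C)C(C)(C)C)CCC[C@@H](O[Si](C)(C)C(C)(C)C)CCC[C@@H](O[Si](C)(C)C(C)(C)C)C[C@@H](C)CC(=O)O1 | intermediate
60 | C25 alcohol of the macrolactone (eight TBS ethers) | CCCC[C@H](C)[C@H]1C[C@@H](O[Si](C)(C)C(C)(C)C)CCC[C@H](O[Si](C)(C)C(C)(C)C)C[C@@H](O[Si](C)(C)C(C)(C)C)C[C@@H](O)CCC[C@H](O[Si](C)(C)C(C)(C)C)CCC[C@@H](O[Si](C)(C)C(C)(C)C)CCC[C@H](O[Si](C)(C)C(C)(C)C)CCC[C@@H](O[Si](C)(C)C(C)(C)C)CCC[C@@H](O[Si](C)(C)C(C)(C)C)C[C@@H](C)CC(=O)O1 | intermediate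
61 | CNP0225459.2, (3R,5R,9R,13S,17S,21R,25S,27S,29S,33S,35R)-35-[(2S)-hexan-2-yl]-5,9,13,17,21,25,27,29,33-nonahydroxy-3-methyl-36-membered lactone | CCCC[C@H](C)[C@H]1C[C@@H](O)CCC[C@H](O)C[C@@H](O)C[C@@H](O)CCC[C@H](O)CCC[C@@H](O)CCC[C@H](O)CCC[C@@H](O)CCC[C@@H](O)C[C@@H](C)CC(=O)O1 | target

**Step count and risks**

Total step count: 43. Longest linear sequence: 28 steps (from 1 through steps 1–6, 13–24 and 34–43).

Steps most likely to fail:

1. Step 41. Methyl transfer to the enoate of a hindered secondary alcohol held in a macrocycle may be sluggish or poorly face-selective, and 1,2-addition at the lactone carbonyl may compete. The fallback sets out from 53 and comes back at 59. Cross-metathesis of the terminal alkene of 53 with methyl acrylate (second-generation Hoveyda–Grubbs catalyst, CH2Cl2, 40 °C) gives the acyclic methyl (E)-enoate F1. Addition of MeMgBr under CuI/(R)-Tol-BINAP to this methyl ester, the substrate class for which the catalyst is established, gives the (3R)-3-methyl ester F2; one further equivalent of the Grignard reagent is allowed for the free O35 hydroxyl. Saponification (LiOH, THF/MeOH/H2O) gives the seco acid F3, and Yamaguchi macrolactonisation at O35 (2,4,6-trichlorobenzoyl chloride, Et3N, THF; then DMAP, toluene, high dilution) gives 59.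

2. Step 40. Oligomerisation may outrun ring closure, or the base may trigger β-elimination of the C5 silyloxy group of the aldehyde before olefination. The fallback sets out from 53 and comes back at 58. Acylation of O35 with acryloyl chloride (i-Pr2NEt, CH2Cl2, 0 °C) gives the acrylate F4. Ring-closing metathesis between the acrylate and the C3 vinyl group (second-generation Grubbs catalyst, toluene, 80 °C, 1 mM) forms the same E-configured C2=C3 bond and gives 58 without any aldehyde or base.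

3. Step 14 (and its repeat, step 18). The functionalised Grignard reagent 17 may be delivered at low titre after Wurtz homocoupling in step 13, so that magnesium bromide opens the epoxide to the bromohydrin faster than copper-mediated C–C coupling occurs. The fallback sets out from 8 and 16 and comes back at 18. Displacement of the bromide of 8 with PhSO2Na (DMF, 60 °C) gives the phenyl sulfone F5. Its lithio derivative (n-BuLi, THF, −78 °C) opens epoxide 16 in the presence of BF3·OEt2 to give the C11-sulfonyl alcohol F6, and reductive desulfonylation with Na/Hg (Na2HPO4, MeOH/THF, −20 °C) gives 18. For the repeat, lithiated F5 opens epoxide 22 in the same way to give the C19-sulfonyl alcohol F7, and the same desulfonylation gives 23.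

**Further compounds**

F1 | step 41 | methyl (2E)-enoate of the C1–C40 chain with free O35–H (eight TBS ethers; O25 PMB) | CCCC[C@H](C)[C@H](O)C[C@@H](O[Si](C)(C)C(C)(C)C)CCC[C@H](O[Si](C)(C)C(C)(C)C)C[C@@H](O[Si](C)(C)C(C)(C)C)C[C@@H](OCc1ccc(OC)cc1)CCC[C@H](O[Si](C)(C)C(C)(C)C)CCC[C@@H](O[Si](C)(C)C(C)(C)C)CCC[C@H](O[Si](C)(C)C(C)(C)C)CCC[C@@H](O[Si](C)(C)C(C)(C)C)CCC[C@@H](O[Si](C)(C)C(C)(C)C)C/C=C/C(=O)OC
F2 | step 41 | methyl (3R)-3-methyl ester of the C1–C40 chain with free O35–H | CCCC[C@H](C)[C@H](O)C[C@@H](O[Si](C)(C)C(C)(C)C)CCC[C@H](O[Si](C)(C)C(C)(C)C)C[C@@H](O[Si](C)(C)C(C)(C)C)C[C@@H](OCc1ccc(OC)cc1)CCC[C@H](O[Si](C)(C)C(C)(C)C)CCC[C@@H](O[Si](C)(C)C(C)(C)C)CCC[C@H](O[Si](C)(C)C(C)(C)C)CCC[C@@H](O[Si](C)(C)C(C)(C)C)CCC[C@@H](O[Si](C)(C)C(C)(C)C)C[C@@H](C)CC(=O)OC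
F3 | step 41 | (3R)-3-methyl seco acid with free O35–H | CCCC[C@H](C)[C@H](O)C[C@@H](O[Si](C)(C)C(C)(C)C)CCC[C@H](O[Si](C)(C)C(C)(C)C)C[C@@H](O[Si](C)(C)C(C)(C)C)C[C@@H](OCc1ccc(OC)cc1)CCC[C@H](O[Si](C)(C)C(C)(C)C)CCC[C@@H](O[Si](C)(C)C(C)(C)C)CCC[C@H](O[Si](C)(C)C(C)(C)C)CCC[C@@H](O[Si](C)(C)C(C)(C)C)CCC[C@@H](O[Si](C)(C)C(C)(C)C)C[C@@H](C)CC(=O)O
F4 | step 40 | O35 acrylate of 53 | CCCC[C@H](C)[C@H](OC(=O)C=C)C[C@@H](O[Si](C)(C)C(C)(C)C)CCC[C@H](O[Si](C)(C)C(C)(C)C)C[C@@H](O[Si](C)(C)C(C)(C)C)C[C@@H](OCc1ccc(OC)cc1)CCC[C@H](O[Si](C)(C)C(C)(C)C)CCC[C@@H](O[Si](C)(C)C(C)(C)C)CCC[C@H](O[Si](C)(C)C(C)(C)C)CCC[C@@H](O[Si](C)(C)C(C)(C)C)CCC[C@@H](O[Si](C)(C)C(C)(C)C)CC=C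
F5 | step 14 | phenyl sulfone from bromide 8 | O=S(=O)(c1ccccc1)CC[C@@H](O[Si](C)(C)C(C)(C)C)CCC[C@H]1COC(C)(C)O1
F6 | step 14 | C11-phenylsulfonyl C3–C18 alcohol, mixture at C11 | C=CC[C@H](O[Si](C)(C)C(C)(C)C)CCC[C@H](O)CC(S(=O)(=O)c1ccccc1)C[C@@H](O[Si](C)(C)C(C)(C)C)CCC[C@H]1COC(C)(C)O1
F7 | step 14 | C19-phenylsulfonyl C3–C26 alcohol, mixture at C19 | C=CC[C@H](O[Si](C)(C)C(C)(C)C)CCC[C@H](O[Si](C)(C)C(C)(C)C)CCC[C@@H](O[Si](C)(C)C(C)(C)C)CCC[C@H](O)CC(S(=O)(=O)c1ccccc1)C[C@@H](O[Si](C)(C)C(C)(C)C)CCC[C@H]1COC(C)(C)O1
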